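The numbers in the tables come from a simulation for an exercise, noise included.

At the last reading, 10.0 d, the dusk run stood at 74.9 % product, still rising from 71.2 % at 8.00 d, and the autumn run stood at 84.7 %.

the same everywhere: free catalyst 7.5 mM; second catalyst 1.5 mM
- autumn: substrate 0.60 M; reagent 1.2 M; run made earlier
- dusk: substrate 1 M; reagent 1.2 M; run made earlier
- gamma: substrate 0.80 M; reagent 1.20 M; time 20 d
- epsilon: substrate 1.5 M; reagent 1.20 M; time 10 d

- autumn (time / d: product / %, substrate / %): 0.833: 19.8, 36.3; 1.67: 38.8, 24.6; 3.00: 57.8, 15.7; 5.00: 72.5, 10.1; 10.0: 84.7, 5.7
- dusk (time / d: product / %, substrate / %): 2.08: 36.5, 23.7; 4.00: 54.2, 16.3; 6.00: 65.1, 12.6; 8.00: 71.2, 10.2; 10.0: 74.9, 9.1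

(scatter of a reading: 0.3 percentage points)

1. the flask that ends with the higher amount of product, in percent of the substrate charged, or "neither" when 2 percentage points or less lies between them (gamma / epsilon / neither)
2. final product, as a percentage of the substrate charged, in gamma
3. final product, as a percentage of the substrate charged, in epsilon

We assume that each product takes one reagent, so epsilon's charge of reagent allows product up to 80.0 % of the substrate charged. We call this the reagent ceiling Y, the charged reagent over the charged substrate, and in epsilon reagent is the limiting reagent. In gamma the same ratio is 150 %, above the whole charge, so there substrate limits instead.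

For the speed we take the dusk run's 74.9 %, the share of its whole charge that the dusk run had reached by 10 d, and assume the same share of Y for epsilon, which puts our estimate for epsilon near 59.9 %. Gamma's substrate charge lies midway between those of autumn and dusk, so we put gamma near 79.8 % at 10 d, with further rise expected up to 20 d, and that estimate already lies 20 percentage points above our estimate for epsilon.

The forecast names gamma, with 84 % in gamma and 59 % in epsilon against our 59.9 %, saying: “Epsilon: reagent is limiting (maximum 80%), giving about 0.9 M product, or about 59%.”

The flasks give 87.8 % in gamma and 61.4 % in epsilon, so gamma ends higher.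

    substrate + free catalyst ⇌ free catalyst + open intermediate (K = 1.90, k = 0.00296 L mol⁻¹ s⁻¹)
    reagent + catalyst intermediate → second catalyst + product (k = 0.00264 L mol⁻¹ s⁻¹)
    second catalyst ⇌ dormant form (K = 11.0, k = 4.01 × 10⁻⁶ s⁻¹)
    second catalyst + open intermediate ⇌ catalyst intermediate (K = 4.06 L mol⁻¹, k = 0.172 L mol⁻¹ s⁻¹)

Epsilon stood at 76.8 % of Y at 10.0 d, with 23 % of its reagent left, and at 100 d it gives 78.7 %, just under Y.

A neighbour of epsilon charged with 0.30 M of reagent has Y = 20.0 %, and the dusk share makes that 15.0 %; the computed flask gives 16.8 % at 10.0 d.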